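A direct plan would couple 3,5-dimethoxyphenylmagnesium bromide with 1,8-dibromooctane to bromide A1, exchange the methyl ethers for silyl ethers and quaternise PPh3 to phosphonium salt A2. It would then join A2 by a Z-selective Wittig reaction to (S)-3-silyloxynonanal A3 (asymmetric allylboration of heptanal, silylation, ozonolysis) and desilylate triether A4.
Its weakest steps would be:
- the exchange of methyl for silyl ethers on the arene, which would cost two operations and add no complexity;
- the Wittig olefination, whose Z/E ratio would rest on kinetic control alone, with an E isomer hard to remove from an oily lipid and a β-silyloxy aldehyde prone to elimination under the basic ylide;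
- the reagent-controlled allylboration, which would consume a stoichiometric chiral borane and leave a minor enantiomer that no later step could remove.

The 17-carbon side chain, with its C8′ Z-olefin and C11′ carbinol, is atom for atom C2–C18 of ricinoleic acid, and ring carbon C5 of the resorcinol is that acid's carboxyl carbon, as in alkylresorcinol biosynthesis. The route therefore takes olefin and carbinol from methyl ricinoleate, inverts C12 once, and grows the arene on C1: the acyl group is added as the last unit to a dioxinone-masked triacetate, and one base-mediated aldol cycloaromatisation closes the benzene ring with the 1,3,5 pattern fixed; saponification and decarboxylation then free the resorcinol. No olefination, asymmetric reagent, aryl–alkyl coupling or hydroxyl protection would be needed.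

Key step: step 6

Assumption: methyl ricinoleate is taken as the commercial (9Z,12R) ester of high isomeric purity, and LiN(iPr)2, LiN(SiMe3)2 and iPrMgCl as commercial solutions.

Step 1
Reactants: 1 methyl ricinoleate [methyl (9Z,12R)-12-hydroxyoctadec-9-enoate]; 2 4-nitrobenzoic acid
Product: 4 methyl (9Z,12S)-12-(4-nitrobenzoyloxy)octadec-9-enoate, via alkoxytriphenylphosphonium 4-nitrobenzoate 3 (not isolated)
Conditions: PPh3 (1.5 equiv), diisopropyl azodicarboxylate (1.5 equiv), 2 (1.5 equiv), THF, 0 °C to rt, 12 h
Reagents that add atoms: none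
Why: In this Mitsunobu esterification the C12 alkoxyphosphonium ion 3 should be displaced by 4-nitrobenzoate in an SN2 reaction with inversion (12R to 12S), the acidic 4-nitrobenzoic acid favouring substitution over elimination at the homoallylic position, while the methyl ester and the Z-olefin are inert.

Step 2
Reactants: 4 methyl (9Z,12S)-12-(4-nitrobenzoyloxy)octadec-9-enoate
Product: 5 methyl (9Z,12S)-12-hydroxyoctadec-9-enoate
Conditions: K2CO3 (0.2 equiv), MeOH, rt, 3 h; chromatography
Reagents that add atoms: none
Why: Carbonate-catalysed transesterification (methanolysis) should cleave the electron-poor aryl ester at the acyl–oxygen bond, so C12 keeps its S configuration, and exchange at the methyl ester is degenerate.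

Step 3
Reactants: 5 methyl (9Z,12S)-12-hydroxyoctadec-9-enoate; 6 N,O-dimethylhydroxylamine hydrochloride
Product: 8 (9Z,12S)-12-hydroxy-N-methoxy-N-methyloctadec-9-enamide, via chloromagnesium N-methoxy-N-methylamide 7 (not isolated)
Conditions: 6 (2.0 equiv), iPrMgCl (2 M in THF, 5.0 equiv), THF, −20 °C to 0 °C, 2 h; aq. NH4Cl
Reagents that add atoms: none
Why: Direct aminolysis of the ester by magnesium amide 7 (Weinreb amide synthesis) should stop at the amide because the chelated tetrahedral adduct is stable, and the C12 carbinol rides through as its magnesium alkoxide.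

Step 4
Reactants: 9 2,2,6-trimethyl-4H-1,3-dioxin-4-one; 10 acetyl chloride
Product: 12 2,2-dimethyl-6-(2-oxopropyl)-4H-1,3-dioxin-4-one, via lithium dienolate 11 (not isolated)
Conditions: 9 (2.0 equiv), LiN(SiMe3)2 (1 M in THF, 2.1 equiv), THF, −78 °C, 1 h; 10 (1.0 equiv), −78 °C, 2 h; aq. NH4Cl; chromatography
Reagents that add atoms: none
Why: γ-Selective C-acylation of the vinylogous ester enolate 11 by the acid chloride (crossed Claisen-type acylation) should give the keto-dioxinone, two equivalents of enolate being used per acyl chloride because the product is more acidic than 9.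

Step 5
Reactants: 12 2,2-dimethyl-6-(2-oxopropyl)-4H-1,3-dioxin-4-one; 8 (9Z,12S)-12-hydroxy-N-methoxy-N-methyloctadec-9-enamide
Product: 14 6-[(12Z,15S)-15-hydroxy-2,4-dioxohenicos-12-en-1-yl]-2,2-dimethyl-4H-1,3-dioxin-4-one, via dilithium dianion 13 (not isolated)
Conditions: 12 (3.0 equiv), LiN(iPr)2 (6.1 equiv), THF, −78 °C, 1 h; 8 (1.0 equiv) in THF, −78 °C to −30 °C, 3 h; 1 M HCl to pH 3 at −30 °C; rapid silica filtration, used at once
Reagents that add atoms: none
Why: The terminal carbanion of dianion 13 is its most nucleophilic site and should add to the Weinreb amide to give a chelated adduct that collapses to the ketone only on work-up (Claisen-type acylation of a 1,3-dicarbonyl dianion), with one equivalent of dianion spent on the carbinol proton and one on the acidic product, and with the olefin and the stereocentre remote from the reacting end.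

Step 6
Reactants: 14 6-[(12Z,15S)-15-hydroxy-2,4-dioxohenicos-12-en-1-yl]-2,2-dimethyl-4H-1,3-dioxin-4-one
Product: 16 7-hydroxy-5-[(8Z,11S)-11-hydroxyheptadec-8-en-1-yl]-2,2-dimethyl-4H-1,3-benzodioxin-4-one, via cyclic aldol adduct 15 (not isolated)
Conditions: Et3N (4 equiv), CH2Cl2, rt, 16 h; 1 M HCl wash; chromatography
Reagents that add atoms: none
Why: Et3N should deprotonate the doubly activated side-chain methylene C1′ of 14 (γ to the dioxinone carbonyl and α to the C2′ ketone), and the resulting vinylogous enolate attacks the C4′ ketone, the former C1 of ricinoleic acid, through the dioxinone α-carbon C5; loss of water from the tertiary aldol 15 and enolisation of the C2′ ketone then give the benzene ring irreversibly. The closest known reaction type is the biomimetic aldol cycloaromatisation of β,δ-diketo-dioxinones to isopropylidene-protected β-resorcylates, which copies the C2-to-C7 aldol closure of a tetraketide by an alkylresorcinol synthase. The six-membered carbocycle closes in a favoured 6-(enolexo)-exo-trig aldol mode. No new stereocentre survives, since the two sp3 centres of 15 become planar on aromatisation, and the side-chain carbinol and Z-olefin are remote spectators under this mild base. The step needs C-aldol closure to win over O-cyclisation to a 4-pyranone and over Claisen closure to an acylphloroglucinol. The dioxinone secures this because it holds the carboxyl carbon and the C3 oxygen as an acetal-locked vinylogous ester that can act neither as an acyl donor nor as a free enol oxygen, and only one six-membered carbon–carbon closure is geometrically possible.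

Step 7
Reactants: 16 7-hydroxy-5-[(8Z,11S)-11-hydroxyheptadec-8-en-1-yl]-2,2-dimethyl-4H-1,3-benzodioxin-4-one
Product: 18 5-[(8Z,11S)-11-hydroxyheptadec-8-en-1-yl]benzene-1,3-diol (target), via resorcylic acid 17 (not isolated)
Conditions: KOH (6 M aq., 15 equiv), MeOH, Ar, sealed tube, 100 °C, 10 h; cool, 2 M HCl to pH 4; chromatography
Reagents that add atoms: none
Why: Hydroxide should open the cyclic acylal (saponification) to acetone and β-resorcylate 17, whose electron-rich ring is protonated at the ipso carbon so that CO2 is lost (protodecarboxylation of a 2,4-dihydroxybenzoic acid), while the isolated Z-olefin and the secondary carbinol are inert to aqueous alkali.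

Compound list
1 | methyl ricinoleate, methyl (9Z,12R)-12-hydroxyoctadec-9-enoate | CCCCCC[C@@H](O)C/C=C\CCCCCCCC(=O)OC | starting material
2 | 4-nitrobenzoic acid | OC(=O)c1ccc(cc1)[N+](=O)[O-] | starting material
3 | {[(9Z,12R)-1-methoxy-1-oxooctadec-9-en-12-yl]oxy}triphenylphosphonium 4-nitrobenzoate (formed in the flask) | CCCCCC[C@@H](O[P+](c1ccccc1)(c1ccccc1)c1ccccc1)C/C=C\CCCCCCCC(=O)OC.[O-]C(=O)c1ccc(cc1)[N+](=O)[O-] | intermediate
4 | methyl (9Z,12S)-12-(4-nitrobenzoyloxy)octadec-9-enoate | CCCCCC[C@H](OC(=O)c1ccc(cc1)[N+](=O)[O-])C/C=C\CCCCCCCC(=O)OC | intermediate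
5 | methyl (9Z,12S)-12-hydroxyoctadec-9-enoate | CCCCCC[C@H](O)C/C=C\CCCCCCCC(=O)OC | intermediate
6 | N,O-dimethylhydroxylamine hydrochloride | CNOC.Cl | starting material
7 | chloromagnesium N-methoxy-N-methylamide (formed in the flask) | CN(OC)[Mg]Cl | intermediate
8 | (9Z,12S)-12-hydroxy-N-methoxy-N-methyloctadec-9-enamide | CCCCCC[C@H](O)C/C=C\CCCCCCCC(=O)N(C)OC | intermediate
9 | 2,2,6-trimethyl-4H-1,3-dioxin-4-one | CC1=CC(=O)OC(C)(C)O1 | starting material
10 | acetyl chloride | CC(Cl)=O | starting material
11 | lithium 2,2-dimethyl-6-methylidene-6H-1,3-dioxin-4-olate, the dienolate of 9 (formed in the flask) | [Li+].[O-]C1=CC(=C)OC(C)(C)O1 | intermediate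
12 | 2,2-dimethyl-6-(2-oxopropyl)-4H-1,3-dioxin-4-one | CC(=O)CC1=CC(=O)OC(C)(C)O1 | intermediate
13 | dilithium dianion of 12, drawn as the bis-enolate (formed in the flask) | [Li+].[Li+].C=C([O-])C=C1C=C([O-])OC(C)(C)O1 | intermediate
14 | 6-[(12Z,15S)-15-hydroxy-2,4-dioxohenicos-12-en-1-yl]-2,2-dimethyl-4H-1,3-dioxin-4-one | CCCCCC[C@H](O)C/C=C\CCCCCCCC(=O)CC(=O)CC1=CC(=O)OC(C)(C)O1 | intermediate
15 | 5-hydroxy-5-[(8Z,11S)-11-hydroxyheptadec-8-en-1-yl]-2,2-dimethyl-4a,5-dihydro-4H-1,3-benzodioxine-4,7(6H)-dione, epimers at C4a and C5 (formed in the flask) | CCCCCC[C@H](O)C/C=C\CCCCCCCC1(O)CC(=O)C=C2OC(C)(C)OC(=O)C12 | intermediate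
16 | 7-hydroxy-5-[(8Z,11S)-11-hydroxyheptadec-8-en-1-yl]-2,2-dimethyl-4H-1,3-benzodioxin-4-one | CCCCCC[C@H](O)C/C=C\CCCCCCCc1cc(O)cc2OC(C)(C)OC(=O)c12 | intermediate
17 | 2,4-dihydroxy-6-[(8Z,11S)-11-hydroxyheptadec-8-en-1-yl]benzoic acid, present as its potassium salt (formed in the flask) | CCCCCC[C@H](O)C/C=C\CCCCCCCc1cc(O)cc(O)c1C(=O)O | intermediate
18 | 5-[(8Z,11S)-11-hydroxyheptadec-8-en-1-yl]benzene-1,3-diol | CCCCCC[C@H](O)C/C=C\CCCCCCCc1cc(O)cc(O)c1 | target

Total step count: 7. Longest linear sequence: 6 (steps 1, 2, 3, 5, 6, 7); step 4 is a one-step side branch.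

Steps most likely to fail

Step 5. Proton transfer could stall the Claisen condensation: the free carbinol quenches dianion, the resulting lithium alkoxide may aggregate with the remaining dianion, and the amide may be enolised instead of attacked. The fallback would set out from 8, which would be silylated (Et3SiCl, imidazole, CH2Cl2) to (9Z,12S)-N-methoxy-N-methyl-12-(triethylsilyloxy)octadec-9-enamide F1. Acylation of dianion 13 (now 2 equiv) with F1 would give 6-[(12Z,15S)-2,4-dioxo-15-(triethylsilyloxy)henicos-12-en-1-yl]-2,2-dimethyl-4H-1,3-dioxin-4-one F2. Mild acid (AcOH/THF/H2O, rt) would remove the silyl group and return the route to 14.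

Step 1. Elimination of the activated homoallylic alkoxyphosphonium ion towards a conjugated diene, or partial retention through an acyloxyphosphonium pathway, could erode yield and configurational purity. The fallback would set out from 1 and separate activation from displacement. MsCl and Et3N in CH2Cl2 at 0 °C would give methyl (9Z,12R)-12-(methanesulfonyloxy)octadec-9-enoate F3. Displacement with CsOAc and 18-crown-6 in toluene at 80 °C would give, with inversion, methyl (9Z,12S)-12-acetoxyoctadec-9-enoate F4. Methanolysis with K2CO3 in MeOH would bring the route back at 5.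

Step 7. Decarboxylation could remain incomplete, and the resorcinolate could be degraded oxidatively during long heating in strong alkali. The fallback would set out from 14 and free the carboxyl group under neutral conditions.
- Heating 14 in toluene at 110 °C with allyl alcohol (20 equiv) would expel acetone and give the acylketene (15Z,18S)-18-hydroxy-3,5,7-trioxotetracosa-1,15-dien-1-one F5.
- The excess primary alcohol would trap F5, ahead of the remote secondary hydroxyl, as allyl (15Z,18S)-18-hydroxy-3,5,7-trioxotetracos-15-enoate F6.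
- Cs2CO3 in iPrOH followed by HCl would aromatise F6 by the same aldol closure to allyl 2,4-dihydroxy-6-[(8Z,11S)-11-hydroxyheptadec-8-en-1-yl]benzoate F7.
- Pd(PPh3)4 and morpholine in THF at rt would transfer the allyl group and return the route to 17, which would lose CO2 on warming in toluene at 100 °C to give 18.

Further compounds
F1 | step 5 | (9Z,12S)-N-methoxy-N-methyl-12-(triethylsilyloxy)octadec-9-enamide | CCCCCC[C@H](O[Si](CC)(CC)CC)C/C=C\CCCCCCCC(=O)N(C)OC
F2 | step 5 | 6-[(12Z,15S)-2,4-dioxo-15-(triethylsilyloxy)henicos-12-en-1-yl]-2,2-dimethyl-4H-1,3-dioxin-4-one | CCCCCC[C@H](O[Si](CC)(CC)CC)C/C=C\CCCCCCCC(=O)CC(=O)CC1=CC(=O)OC(C)(C)O1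
F3 | step 1 | methyl (9Z,12R)-12-(methanesulfonyloxy)octadec-9-enoate | CCCCCC[C@@H](OS(C)(=O)=O)C/C=C\CCCCCCCC(=O)OC
F4 | step 1 | methyl (9Z,12S)-12-acetoxyoctadec-9-enoate | CCCCCC[C@H](OC(C)=O)C/C=C\CCCCCCCC(=O)OC
F5 | step 7 | (15Z,18S)-18-hydroxy-3,5,7-trioxotetracosa-1,15-dien-1-one (acylketene, formed in the flask) | CCCCCC[C@H](O)C/C=C\CCCCCCCC(=O)CC(=O)CC(=O)C=C=O
F6 | step 7 | allyl (15Z,18S)-18-hydroxy-3,5,7-trioxotetracos-15-enoate | CCCCCC[C@H](O)C/C=C\CCCCCCCC(=O)CC(=O)CC(=O)CC(=O)OCC=C
F7 | step 7 | allyl 2,4-dihydroxy-6-[(8Z,11S)-11-hydroxyheptadec-8-en-1-yl]benzoate | CCCCCC[C@H](O)C/C=C\CCCCCCCc1cc(O)cc(O)c1C(=O)OCC=C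
A1 | direct plan | 1-(8-bromooctyl)-3,5-dimethoxybenzene | COc1cc(CCCCCCCCBr)cc(OC)c1
A2 | direct plan | {8-[3,5-bis(tert-butyldimethylsilyloxy)phenyl]octyl}triphenylphosphonium bromide | CC(C)(C)[Si](C)(C)Oc1cc(CCCCCCCC[P+](c2ccccc2)(c2ccccc2)c2ccccc2)cc(O[Si](C)(C)C(C)(C)C)c1.[Br-]
A3 | direct plan | (S)-3-(tert-butyldimethylsilyloxy)nonanal | CCCCCC[C@H](O[Si](C)(C)C(C)(C)C)CC=O
A4 | direct plan | 5-[(8Z,11S)-11-(tert-butyldimethylsilyloxy)heptadec-8-en-1-yl]-1,3-bis(tert-butyldimethylsilyloxy)benzene | CCCCCC[C@H](O[Si](C)(C)C(C)(C)C)C/C=C\CCCCCCCc1cc(O[Si](C)(C)C(C)(C)C)cc(O[Si](C)(C)C(C)(C)C)c1
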